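**Retrosynthetic overview**

- Feature: the carbocycle C4a–C5–C6–C7–C8–C8a holds the only stereocentre (C5, octyl). Its neighbour C4a carries the exocyclic carbon C4, and the next ring atom C8a carries a heteroatom (N1). This 1,2-pattern is what a [4+2] adduct of a 1-oxygenated butadiene (C8a–C8–C7–C6) with an (E)-enal (C4–C4a–C5) leaves behind.
- Late stage: the CH2OH group comes from the C2 methyl group (SeO2, then NaBH4). The N-methoxy-4-pyridone ring is opened at N1–C2 and N1–C8a to an allenyl β-diketone and methoxyamine. C3–C4 comes from lithiated methoxyallene and an aldehyde.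
- Key disconnection: C4a–C8a and C5–C6, an amine-catalysed enantioselective Diels–Alder reaction of (E)-undec-2-enal with an (E)-1-silyloxybutadiene. It sets C5; the two extra centres of the adduct are later flattened to sp2 carbons.
- Ring order: carbocycle first (step 2), pyridone ring second (step 8).

Key step: step 2

Remark: C5 of the target is read from the SMILES as R. The silyl group on the diene is triisopropylsilyl, so that the dienol ether better survives the wet ammonium-salt medium of the cycloaddition.

**Route**

Step 1
Reactants: 1 crotonaldehyde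
Product: 2 (E)-1-[(triisopropylsilyl)oxy]buta-1,3-diene
Conditions: TIPSOTf, NEt3, Et2O, 0 °C → rt; distillation
Reagents that add atoms: triisopropylsilyl trifluoromethanesulfonate, CC(C)[Si](C(C)C)(C(C)C)OS(=O)(=O)C(F)(F)F
Why: O-silylation of the enal followed by γ-deprotonation of the silyloxocarbenium ion by the amine (vinylogous silyl enol ether formation) should give mainly the (E)-dienol ether, and any minor Z isomer cannot reach the s-cis conformation and stays a spectator in step 2.

Step 2
Reactants: 3 (E)-undec-2-enal; 2 (E)-1-[(triisopropylsilyl)oxy]buta-1,3-diene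
Product: 6 (1S,2R,6R)-6-octyl-2-[(triisopropylsilyl)oxy]cyclohex-3-ene-1-carbaldehyde, via dienophile iminium ion 4 (not isolated), via cycloadduct iminium ion 5 (not isolated)
Conditions: (2R,5R)-5-benzyl-2-tert-butyl-3-methylimidazolidin-4-one trifluoroacetate (20 mol %), 2 (2.5 equiv), MeCN/H2O 98:2, 0 °C
Reagents that add atoms: water, O
Why: The secondary amine condenses with 3 to the (E)-iminium ion 4, whose lowered LUMO makes it the dienophile; diene 2 adds across Cα=Cβ in a concerted but asynchronous [4+2] cycloaddition, its free terminus bonding to the β-carbon (future C5–C6) ahead of the oxygen-bearing terminus bonding to the α-carbon (future C4a–C8a), and hydrolysis of the adduct iminium ion 5 releases 6 and the amine. The closest known reaction type is the imidazolidinone-catalysed Diels–Alder reaction of enals with acyclic dienes, 1-acyloxybutadienes among them. The six-membered carbocycle is closed by the intermolecular cycloaddition itself, both ring bonds forming suprafacially in one step. The octyl-bearing carbon is set by the catalyst: in the (2R,5R) series the benzyl group covers one face of the iminium ion, so the diene reaches the β-carbon from the side on which Cα, octyl and H run counterclockwise and the (R) centre results; the formyl carbon is fixed trans to octyl by the E geometry of the enal, and the silyloxy carbon cis to formyl by endo approach of the (E)-diene. The step needs enantiofacial selectivity, which the catalyst supplies, and ortho regiochemistry, which the 1-silyloxy group secures by placing the largest HOMO coefficient on the remote diene terminus. Only the octyl centre has to be clean, because the formyl- and silyloxy-bearing carbons become sp2 in steps 7 and 8, so exo adduct or material epimerised next to the aldehyde converges on the same product.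

Step 3
Reactants: 6 (1S,2R,6R)-6-octyl-2-[(triisopropylsilyl)oxy]cyclohex-3-ene-1-carbaldehyde
Product: 7 (1S,2R,6R)-2-octyl-6-[(triisopropylsilyl)oxy]cyclohexane-1-carbaldehyde
Conditions: H2 (1 atm), 5% Rh/Al2O3, EtOAc, rt
Reagents that add atoms: none
Why: Heterogeneous hydrogenation should saturate the cis-disubstituted ring alkene without touching the aliphatic aldehyde or the silyl ether, rhodium on alumina being chosen because it causes little allylic C–O hydrogenolysis or double-bond migration, and no stereocentre is formed.

Step 4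
Reactants: 8 methyl propargyl ether
Product: 9 methoxyallene
Conditions: KOtBu (10 mol %), neat, 70 °C; distillation
Reagents that add atoms: none
Why: Base-catalysed propargyl-to-allenyl prototropic isomerisation of a propargyl ether stops at the alkoxyallene, which is distilled away from the catalyst.

Step 5
Reactants: 9 methoxyallene; 7 (1S,2R,6R)-2-octyl-6-[(triisopropylsilyl)oxy]cyclohexane-1-carbaldehyde
Product: 11 2-methoxy-1-{(1R,2R,6R)-2-octyl-6-[(triisopropylsilyl)oxy]cyclohexyl}buta-2,3-dien-1-ol as a mixture of carbinol epimers, via 1-lithio-1-methoxyallene 10 (not isolated)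
Conditions: n-BuLi, THF, −40 °C; then 7, −78 °C; H2O quench
Reagents that add atoms: none
Why: n-BuLi removes the oxygen-activated C1–H of the allene and the lithiated alkoxyallene adds 1,2 to the aldehyde (carbonyl addition, forming C3–C4), the new carbinol centre being left uncontrolled because it is oxidised in step 7; the ring geometry is unchanged and the descriptor at the ring carbon changes only through CIP priorities.

Step 6
Reactants: 11 2-methoxy-1-{(1R,2R,6R)-2-octyl-6-[(triisopropylsilyl)oxy]cyclohexyl}buta-2,3-dien-1-ol
Product: 12 (1R,2S,3R)-2-(1-hydroxy-2-methoxybuta-2,3-dien-1-yl)-3-octylcyclohexan-1-ol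
Conditions: Bu4NF (TBAF), THF, 0 °C → rt; NEt3-deactivated silica
Reagents that add atoms: none
Why: Fluoride cleaves the Si–O bond under basic, non-acidic conditions that should leave the acid-sensitive allenyl enol ether intact.

Step 7
Reactants: 12 (1R,2S,3R)-2-(1-hydroxy-2-methoxybuta-2,3-dien-1-yl)-3-octylcyclohexan-1-ol
Product: 13 (3R)-2-(2-methoxybuta-2,3-dienoyl)-3-octylcyclohexan-1-one
Conditions: Dess–Martin periodinane (3 equiv), NaHCO3, CH2Cl2, 0 °C → rt; used crude
Reagents that add atoms: none
Why: Dess–Martin oxidation should convert both secondary alcohols into ketones under buffered conditions, giving the enolisable allenyl β-diketone in which the formyl- and silyloxy-derived centres are gone, while the octyl centre, which is not α to a carbonyl group, stays untouched.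

Step 8
Reactants: 13 (3R)-2-(2-methoxybuta-2,3-dienoyl)-3-octylcyclohexan-1-one; 14 O-methylhydroxylamine hydrochloride
Product: 16 (5R)-1,3-dimethoxy-2-methyl-5-octyl-5,6,7,8-tetrahydroquinolin-4(1H)-one, via methoxyamino enone 15 (not isolated)
Conditions: NaOAc, MeOH, 0 °C → rt; then AcOH, 60 °C
Reagents that add atoms: none
Why: Methoxyamine adds in aza-Michael fashion to the central allene carbon of the allenyl ketone (known amine addition to 1,2-allenyl ketones) to give the enaminone 15, whose nitrogen then condenses with the ring ketone in a six-membered cyclodehydration driven by formation of the aromatic 4-pyridone, as in pyridone syntheses from 1,3,5-tricarbonyl compounds and amines, and initial condensation at the ring ketone would converge on the same product.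

Step 9
Reactants: 16 (5R)-1,3-dimethoxy-2-methyl-5-octyl-5,6,7,8-tetrahydroquinolin-4(1H)-one
Product: 17 (5R)-1,3-dimethoxy-5-octyl-4-oxo-1,4,5,6,7,8-hexahydroquinoline-2-carbaldehyde
Conditions: SeO2 (1.5 equiv), 1,4-dioxane, 80 °C
Reagents that add atoms: selenium dioxide, O=[Se]=O
Why: Riley oxidation through the exocyclic methylene tautomer of the 2-methyl-4-pyridone, a position this reagent is known to oxidise in 3-alkoxy-2-methyl-4-pyridones and -pyranones, should give the aldehyde, while C5–H is not activated and the stereocentre is retained.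

Step 10
Reactants: 17 (5R)-1,3-dimethoxy-5-octyl-4-oxo-1,4,5,6,7,8-hexahydroquinoline-2-carbaldehyde
Product: 18 (5R)-2-(hydroxymethyl)-1,3-dimethoxy-5-octyl-5,6,7,8-tetrahydroquinolin-4(1H)-one
Conditions: NaBH4, MeOH, 0 °C
Reagents that add atoms: none
Why: Hydride reduction with NaBH4 is chemoselective for the aldehyde, the vinylogous amide carbonyl of the pyridone and the N–O bond being inert to it.

**Compound list**

1 | crotonaldehyde, (E)-but-2-enal | C/C=C/C=O | starting material
2 | (E)-1-[(triisopropylsilyl)oxy]buta-1,3-diene | C=C/C=C/O[Si](C(C)C)(C(C)C)C(C)C | intermediate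
3 | (E)-undec-2-enal | CCCCCCCC/C=C/C=O | starting material
4 | dienophile iminium ion: (E)-iminium trifluoroacetate formed from 3 and (2R,5R)-5-benzyl-2-tert-butyl-3-methylimidazolidin-4-one | CN1C(=O)[C@@H](Cc2ccccc2)/[N+](=C\C=C\CCCCCCCC)[C@H]1C(C)(C)C.[O-]C(=O)C(F)(F)F | intermediate (not isolated)
5 | cycloadduct iminium ion: iminium trifluoroacetate of 6 with the same amine | CN1C(=O)[C@@H](Cc2ccccc2)/[N+](=C\[C@@H]3[C@H](O[Si](C(C)C)(C(C)C)C(C)C)C=CC[C@H]3CCCCCCCC)[C@H]1C(C)(C)C.[O-]C(=O)C(F)(F)F | intermediate (not isolated)
6 | (1S,2R,6R)-6-octyl-2-[(triisopropylsilyl)oxy]cyclohex-3-ene-1-carbaldehyde (silyloxy cis, octyl trans to formyl) | CCCCCCCC[C@@H]1CC=C[C@@H](O[Si](C(C)C)(C(C)C)C(C)C)[C@H]1C=O | intermediate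
7 | (1S,2R,6R)-2-octyl-6-[(triisopropylsilyl)oxy]cyclohexane-1-carbaldehyde | CCCCCCCC[C@@H]1CCC[C@@H](O[Si](C(C)C)(C(C)C)C(C)C)[C@H]1C=O | intermediate
8 | methyl propargyl ether, 3-methoxyprop-1-yne | COCC#C | starting material
9 | methoxyallene, 1-methoxypropa-1,2-diene | COC=C=C | intermediate
10 | 1-lithio-1-methoxyallene | [Li]C(OC)=C=C | intermediate (not isolated)
11 | 2-methoxy-1-{(1R,2R,6R)-2-octyl-6-[(triisopropylsilyl)oxy]cyclohexyl}buta-2,3-dien-1-ol, carbinol epimers | CCCCCCCC[C@@H]1CCC[C@@H](O[Si](C(C)C)(C(C)C)C(C)C)[C@H]1C(O)C(OC)=C=C | intermediate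
12 | (1R,2S,3R)-2-(1-hydroxy-2-methoxybuta-2,3-dien-1-yl)-3-octylcyclohexan-1-ol, carbinol epimers | CCCCCCCC[C@@H]1CCC[C@@H](O)[C@H]1C(O)C(OC)=C=C | intermediate
13 | (3R)-2-(2-methoxybuta-2,3-dienoyl)-3-octylcyclohexan-1-one, keto–enol mixture | CCCCCCCC[C@@H]1CCCC(=O)C1C(=O)C(OC)=C=C | intermediate
14 | O-methylhydroxylamine hydrochloride | CON.Cl | starting material
15 | (3R)-2-[(E)-2-methoxy-3-(methoxyamino)but-2-enoyl]-3-octylcyclohexan-1-one, N–H on the side of the acyl carbonyl | CCCCCCCC[C@@H]1CCCC(=O)C1C(=O)/C(OC)=C(/C)NOC | intermediate (not isolated)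
16 | (5R)-1,3-dimethoxy-2-methyl-5-octyl-5,6,7,8-tetrahydroquinolin-4(1H)-one | CCCCCCCC[C@@H]1CCCc2c1c(=O)c(OC)c(C)n2OC | intermediate
17 | (5R)-1,3-dimethoxy-5-octyl-4-oxo-1,4,5,6,7,8-hexahydroquinoline-2-carbaldehyde | CCCCCCCC[C@@H]1CCCc2c1c(=O)c(OC)c(C=O)n2OC | intermediate
18 | (5R)-2-(hydroxymethyl)-1,3-dimethoxy-5-octyl-5,6,7,8-tetrahydroquinolin-4(1H)-one | CCCCCCCC[C@@H]1CCCc2c1c(=O)c(OC)c(CO)n2OC | target

**Step count**

Total steps: 10. Longest linear sequence: 9 (steps 1, 2, 3, 5, 6, 7, 8, 9, 10; step 4 is a one-step side branch).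

**Steps most likely to fail**

1. Step 2. What may go wrong: protonolysis of the silyl dienol ether by the wet ammonium salt. A stepwise pathway may also lose the silyl group from the oxocarbenium intermediate before the second bond forms, giving open-chain conjugate adduct instead of the ring. Turnover with a β-alkyl enal may be slow.
Fallback, from 3 back to 6, with auxiliary control instead of amine catalysis: the enal is oxidised with NaClO2/NaH2PO4/2-methylbut-2-ene (Pinnick oxidation) to (E)-undec-2-enoic acid F1. Through its pivaloyl mixed anhydride (PivCl, NEt3; then (R)-4-benzyloxazolidin-2-one, LiCl) this becomes (R)-4-benzyl-3-[(E)-undec-2-enoyl]oxazolidin-2-one F2. An Et2AlCl-promoted Diels–Alder reaction of F2 with 2 (CH2Cl2, −78 °C) should run through the chelated s-cis imide, the diene adding anti to the benzyl group, to give (R)-4-benzyl-3-{(1S,2R,6R)-6-octyl-2-[(triisopropylsilyl)oxy]cyclohex-3-ene-1-carbonyl}oxazolidin-2-one F3. LiBH4/H2O in Et2O removes the auxiliary reductively to give {(1R,2R,6R)-6-octyl-2-[(triisopropylsilyl)oxy]cyclohex-3-en-1-yl}methanol F4, and Dess–Martin oxidation returns 6.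

2. Step 7. What may go wrong: in the allenyl β-diketone the enol oxygen may add to the allene before nitrogen is introduced, closing a 4-pyranone that exchanges its ring oxygen for N–OMe only sluggishly. The electrophilic allenyl ketone may also oligomerise. The same fallback answers a poor step 8.
Fallback, from 11 back to 15 and hence 16, introducing nitrogen before the ring ketone exists: Dess–Martin oxidation (NaHCO3, CH2Cl2) of the allenyl carbinol alone, with the ring oxygen still silylated, should give 2-methoxy-1-{(1S,2R,6R)-2-octyl-6-[(triisopropylsilyl)oxy]cyclohexyl}buta-2,3-dien-1-one F5. Methoxyamine (14, NaOAc, MeOH) adds to the allene to give the push–pull enaminone (E)-2-methoxy-3-(methoxyamino)-1-{(1S,2R,6R)-2-octyl-6-[(triisopropylsilyl)oxy]cyclohexyl}but-2-en-1-one F6. Bu4NF then frees (E)-1-[(1S,2R,6R)-2-hydroxy-6-octylcyclohexyl]-2-methoxy-3-(methoxyamino)but-2-en-1-one F7. Dess–Martin oxidation of the ring alcohol gives 15, which closes to 16 on warming with AcOH as in step 8.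

3. Step 9. What may go wrong: oxidation at the wrong α-carbon, since the C8 ring methylene is activated by the pyridone in the same way as the C2 methyl group; over-oxidation of the aldehyde to the acid is also possible.
Fallback, from 16 directly to 18, anionic instead of oxidative C–H functionalisation: kinetic lateral deprotonation of the 2-methyl group with LiN(SiMe3)2 in THF at −78 °C. The primary C–H flanked by the 3-methoxy and N-methoxy oxygens should be removed in preference to the secondary C8–H. The extended enolate is then trapped at the exocyclic carbon with 3-phenyl-2-(phenylsulfonyl)oxaziridine, giving 18 without passing through 17.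

**Further compounds**

F1 | step 2 | (E)-undec-2-enoic acid | CCCCCCCC/C=C/C(=O)O
F2 | step 2 | (R)-4-benzyl-3-[(E)-undec-2-enoyl]oxazolidin-2-one | CCCCCCCC/C=C/C(=O)N1[C@H](Cc2ccccc2)COC1=O
F3 | step 2 | (R)-4-benzyl-3-{(1S,2R,6R)-6-octyl-2-[(triisopropylsilyl)oxy]cyclohex-3-ene-1-carbonyl}oxazolidin-2-one | CCCCCCCC[C@@H]1CC=C[C@@H](O[Si](C(C)C)(C(C)C)C(C)C)[C@H]1C(=O)N2[C@H](Cc3ccccc3)COC2=O
F4 | step 2 | {(1R,2R,6R)-6-octyl-2-[(triisopropylsilyl)oxy]cyclohex-3-en-1-yl}methanol | CCCCCCCC[C@@H]1CC=C[C@@H](O[Si](C(C)C)(C(C)C)C(C)C)[C@H]1CO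
F5 | step 7 | 2-methoxy-1-{(1S,2R,6R)-2-octyl-6-[(triisopropylsilyl)oxy]cyclohexyl}buta-2,3-dien-1-one | CCCCCCCC[C@@H]1CCC[C@@H](O[Si](C(C)C)(C(C)C)C(C)C)[C@H]1C(=O)C(OC)=C=C
F6 | step 7 | (E)-2-methoxy-3-(methoxyamino)-1-{(1S,2R,6R)-2-octyl-6-[(triisopropylsilyl)oxy]cyclohexyl}but-2-en-1-one | CCCCCCCC[C@@H]1CCC[C@@H](O[Si](C(C)C)(C(C)C)C(C)C)[C@H]1C(=O)/C(OC)=C(/C)NOC
F7 | step 7 | (E)-1-[(1S,2R,6R)-2-hydroxy-6-octylcyclohexyl]-2-methoxy-3-(methoxyamino)but-2-en-1-one | CCCCCCCC[C@@H]1CCC[C@@H](O)[C@H]1C(=O)/C(OC)=C(/C)NOC
F0 | step 9 | none | none
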